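**Retrosynthetic overview**

- Feature: ring A is a 2-alkylresorcinol in which C1 (O-acetyl) and C3 (free OH) flank C2, the carbon that carries the (CH2)10 chain. This is the oxidation pattern of a symmetric 2-alkylcyclohexane-1,3-dione. Ring B is a C-acylphloroglucinol.
- Late disconnections: the four O-benzyl groups (final hydrogenolysis), then the bond between the chain carbonyl and ring B (Friedel–Crafts acylation of 1,3,5-tris(benzyloxy)benzene by the chain acid).
- Ring A aromaticity is traced back to the mono-benzyl enol ether of the dione. This differentiates O1 from O3, so the acetate goes on the single phenol that aromatisation sets free.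
- Ring A carbocycle: bonds C4–C5 (Michael) and C2–C3 (Claisen) from dimethyl malonate and methyl 13-oxopentadec-14-enoate. The enone comes from tridecanedioic acid through a Weinreb amide and vinylmagnesium bromide.
- Ring order: ring A is closed as the cyclohexanedione in step 5 and aromatised in step 8; ring B is brought in preformed from phloroglucinol.

Key step: step 5

**Remarks on the chemistry**

- The target has no stereocentre. The 1,3-dicarbonyl intermediates are drawn as keto forms but exist as enol mixtures; their sp3 centres are labile, unspecified, and disappear on aromatisation.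
- The enol acetate of the dione would map most directly onto ring A. As a vinylogous anhydride it is not expected to survive a dehydrogenation, and the free phenol it would deliver would be acylated when the chain acid is activated. The desymmetrising enol derivative is therefore the benzyl ether, and the phenol released on aromatisation is acetylated.

**Route**

Step 1
Reactants: 1 tridecanedioic acid
Product: 2 dimethyl tridecanedioate
Conditions: MeOH, H2SO4 (cat.), reflux
Reagents that add atoms: methanol, CO
Why: Fischer esterification in excess methanol should convert both carboxylic acids into methyl esters.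

Step 2
Reactants: 2 dimethyl tridecanedioate
Product: 3 13-methoxy-13-oxotridecanoic acid
Conditions: Ba(OH)2 (0.5 equiv), MeOH, rt; then aq HCl
Reagents that add atoms: barium hydroxide, [Ba+2].[OH-].[OH-]
Why: Half-saponification should stop at the monoester because the barium salt of the half-ester precipitates from methanol and is thereby withdrawn from a second hydrolysis.

Step 3
Reactants: 3 13-methoxy-13-oxotridecanoic acid
Product: 5 methyl 13-[methoxy(methyl)amino]-13-oxotridecanoate, via acyl imidazolide 4 (not isolated)
Conditions: CDI (1.1 equiv), CH2Cl2, rt; then MeNHOMe·HCl (1.2 equiv), rt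
Reagents that add atoms: N,O-dimethylhydroxylamine hydrochloride, CNOC.Cl
Why: CDI activation followed by aminolysis of the acyl imidazolide is a standard Weinreb amide formation that leaves the methyl ester untouched.

Step 4
Reactants: 5 methyl 13-[methoxy(methyl)amino]-13-oxotridecanoate; 6 vinylmagnesium bromide
Product: 8 methyl 13-oxopentadec-14-enoate, via magnesium hemiaminal 7 (not isolated)
Conditions: 6 (1.3 equiv), THF, −78 to −10 °C; poured into cold 1 M HCl
Reagents that add atoms: none
Why: In this Weinreb ketone synthesis the amide should react faster than the methyl ester at low temperature, the chelated tetrahedral adduct blocks over-addition, and the inverse acidic quench protonates the released amine so that it cannot add to the vinyl ketone.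

Step 5
Reactants: 8 methyl 13-oxopentadec-14-enoate; 9 dimethyl malonate
Product: 11 methyl 3-(11-methoxy-11-oxoundecyl)-2,4-dioxocyclohexane-1-carboxylate, via Michael adduct 10 (not isolated)
Conditions: 9 (1.1 equiv), NaOMe (1.1 equiv), MeOH, 0 °C, slow addition of 8; then reflux; aq HCl
Reagents that add atoms: none
Why: Methoxide deprotonates 9 and the malonate anion adds to the unsubstituted vinyl terminus C15 of 8 (Michael addition, ring A bond C4–C5) to give 10; the ketone then enolises towards its chain-side methylene C12, which attacks one malonate ester carbonyl and expels methoxide (Claisen-type acyl substitution, ring A bond C2–C3), and the product leaves the equilibrium as the sodium enolate of the acidic dione, which is why a full equivalent of NaOMe is used. The closest known reaction type is the malonate–enone annulation to cyclohexane-1,3-diones used for dimedone and for 5-alkylresorcinol precursors. The one ring closed, the six-membered carbocycle of ring A, should form in a 6-(enolendo)-exo-trig mode. No stereocentre has to be controlled, since C1 and C3 of 11 are enolisable, 11 is a racemic tautomer mixture, and both centres become sp2 later. The selectivity needed is regiochemical, with the chain on the carbon between the two carbonyls, and ring size secures it because the other α-carbon of the ketone (C14) could reach a malonate ester only through a four-membered ring. The remote methyl ester matches the methoxide base, and slow addition of 8 to a slight excess of malonate anion at 0 °C should hold back polymerisation and double Michael addition.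

Step 6
Reactants: 11 methyl 3-(11-methoxy-11-oxoundecyl)-2,4-dioxocyclohexane-1-carboxylate
Product: 13 11-(2,6-dioxocyclohexyl)undecanoic acid, via diacid 12 (not isolated)
Conditions: aq NaOH (4 equiv), reflux; then HCl to pH 1, 90 °C
Reagents that add atoms: sodium hydroxide, [Na+].[OH-]
Why: Saponification of both methyl esters followed by acidification and thermal decarboxylation of the ring β-keto acid should give the symmetric 2-alkyl-1,3-dione, which in alkali is protected from retro-Claisen cleavage as its enolate.

Step 7
Reactants: 13 11-(2,6-dioxocyclohexyl)undecanoic acid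
Product: 14 benzyl 11-[2-(benzyloxy)-6-oxocyclohex-1-en-1-yl]undecanoate
Conditions: BnOH (4 equiv), TsOH·H2O (5 mol %), toluene, reflux, Dean–Stark
Reagents that add atoms: benzyl alcohol, OCc1ccccc1
Why: Acid-catalysed azeotropic condensation should give the vinylogous ester by exclusive O-functionalisation together with the Fischer benzyl ester, and because 13 is symmetric only one mono-enol ether can form, which differentiates the two ring A oxygens.

Step 8
Reactants: 14 benzyl 11-[2-(benzyloxy)-6-oxocyclohex-1-en-1-yl]undecanoate
Product: 17 benzyl 11-[2-(benzyloxy)-6-hydroxyphenyl]undecanoate, via silyl dienol ether 15 (not isolated), via cyclohexadienone 16 (not isolated)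
Conditions: TMSOTf (1.3 equiv), Et3N (2 equiv), CH2Cl2, 0 °C; solvent exchanged; Pd(OAc)2 (1.1 equiv), MeCN, rt
Reagents that add atoms: none
Why: Soft enolisation towards the α'-methylene, as in the preparation of Danishefsky-type dienes, should leave the ester untouched, and Saegusa–Ito oxidation with divalent palladium then introduces the second ring double bond to give a cyclohexadienone that tautomerises to the phenol.

Step 9
Reactants: 17 benzyl 11-[2-(benzyloxy)-6-hydroxyphenyl]undecanoate
Product: 18 11-[2-(benzyloxy)-6-hydroxyphenyl]undecanoic acid
Conditions: LiOH (3 equiv), THF/H2O, 40 °C; then aq HCl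
Reagents that add atoms: lithium hydroxide, [Li+].[OH-]
Why: Ester saponification should free the chain acid while the aryl benzyl ether and the phenol are inert to LiOH.

Step 10
Reactants: 18 11-[2-(benzyloxy)-6-hydroxyphenyl]undecanoic acid
Product: 20 11-[2-(acetyloxy)-6-(benzyloxy)phenyl]undecanoic acid, via mixed anhydride 19 (not isolated)
Conditions: Ac2O (4 equiv), pyridine, DMAP (cat.), CH2Cl2, 0 °C to rt; then H2O, rt; dilute HCl wash
Reagents that add atoms: acetic anhydride, CC(=O)OC(C)=O
Why: DMAP-catalysed O-acetylation of the single free phenol should be clean, and the mixed anhydride formed at the carboxyl group is hydrolysed back by aqueous pyridine far faster than the aryl acetate.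

Step 11
Reactants: 21 phloroglucinol
Product: 22 benzene-1,3,5-triyl triacetate
Conditions: Ac2O, pyridine, rt
Reagents that add atoms: acetic anhydride, CC(=O)OC(C)=O
Why: Exhaustive O-acetylation of the three phenols is a routine acylation.

Step 12
Reactants: 22 benzene-1,3,5-triyl triacetate
Product: 23 1,3,5-tris(benzyloxy)benzene
Conditions: BnCl (3.5 equiv), NaH (7 equiv), DMF, 0 °C; H2O (3 equiv) added slowly, 0 °C to rt
Reagents that add atoms: benzyl chloride, ClCc1ccccc1
Why: In this deacetylation–Williamson etherification the hydroxide generated slowly from NaH and water releases the phenoxides one at a time in excess benzyl chloride, so that O-benzylation should outrun the C-benzylation that spoils direct alkylation of phloroglucinol.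

Step 13
Reactants: 20 11-[2-(acetyloxy)-6-(benzyloxy)phenyl]undecanoic acid; 23 1,3,5-tris(benzyloxy)benzene
Product: 25 3-(benzyloxy)-2-{11-oxo-11-[2,4,6-tris(benzyloxy)phenyl]undecyl}phenyl acetate, via acyl trifluoroacetate 24 (not isolated)
Conditions: TFAA (1.5 equiv), CH2Cl2, 0 °C, 30 min; then 23 (1.2 equiv), 0 °C to rt; cold aq NaHCO3
Reagents that add atoms: none
Why: Friedel–Crafts acylation by the mixed-anhydride method should acylate the triply alkoxy-activated ring of 23 at any of its three equivalent CH positions without a metal Lewis acid, which spares the benzyl ethers and the aryl acetate, and the ketone formed deactivates ring B against a second acylation.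

Step 14
Reactants: 25 3-(benzyloxy)-2-{11-oxo-11-[2,4,6-tris(benzyloxy)phenyl]undecyl}phenyl acetate
Product: 26 3-hydroxy-2-[11-oxo-11-(2,4,6-trihydroxyphenyl)undecyl]phenyl acetate
Conditions: H2 (1 atm), 10% Pd/C, EtOAc, rt
Reagents that add atoms: none
Why: Hydrogenolysis should remove the four O-benzyl groups while the aryl acetate is inert and the hydrogen-bonded 2,4,6-trihydroxyphenyl ketone resists reduction in a non-alcoholic solvent at low pressure.

**Compound list**

1 | tridecanedioic acid | OC(=O)CCCCCCCCCCCC(=O)O | starting material
2 | dimethyl tridecanedioate | COC(=O)CCCCCCCCCCCC(=O)OC | intermediate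
3 | 13-methoxy-13-oxotridecanoic acid | COC(=O)CCCCCCCCCCCC(=O)O | intermediate
4 | methyl 13-(1H-imidazol-1-yl)-13-oxotridecanoate (acyl imidazolide, not isolated) | COC(=O)CCCCCCCCCCCC(=O)n1ccnc1 | intermediate
5 | methyl 13-[methoxy(methyl)amino]-13-oxotridecanoate | COC(=O)CCCCCCCCCCCC(=O)N(C)OC | intermediate
6 | vinylmagnesium bromide | C=C[Mg]Br | starting material
7 | methyl 13-[(bromomagnesio)oxy]-13-[methoxy(methyl)amino]pentadec-14-enoate (magnesium hemiaminal, not isolated) | C=CC(O[Mg]Br)(CCCCCCCCCCCC(=O)OC)N(C)OC | intermediate
8 | methyl 13-oxopentadec-14-enoate | C=CC(=O)CCCCCCCCCCCC(=O)OC | intermediate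
9 | dimethyl malonate | COC(=O)CC(=O)OC | starting material
10 | trimethyl 4-oxopentadecane-1,1,15-tricarboxylate (Michael adduct, not isolated) | COC(=O)C(CCC(=O)CCCCCCCCCCCC(=O)OC)C(=O)OC | intermediate
11 | methyl 3-(11-methoxy-11-oxoundecyl)-2,4-dioxocyclohexane-1-carboxylate (racemic, enolised) | COC(=O)C1CCC(=O)C(CCCCCCCCCCC(=O)OC)C1=O | intermediate
12 | 3-(10-carboxydecyl)-2,4-dioxocyclohexane-1-carboxylic acid (diacid, not isolated) | OC(=O)C1CCC(=O)C(CCCCCCCCCCC(=O)O)C1=O | intermediate
13 | 11-(2,6-dioxocyclohexyl)undecanoic acid (enolised) | OC(=O)CCCCCCCCCCC1C(=O)CCCC1=O | intermediate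
14 | benzyl 11-[2-(benzyloxy)-6-oxocyclohex-1-en-1-yl]undecanoate | O=C(CCCCCCCCCCC1=C(OCc2ccccc2)CCCC1=O)OCc1ccccc1 | intermediate
15 | benzyl 11-{2-(benzyloxy)-6-[(trimethylsilyl)oxy]cyclohexa-1,5-dien-1-yl}undecanoate (silyl dienol ether, not isolated) | O=C(CCCCCCCCCCC1=C(OCc2ccccc2)CCC=C1O[Si](C)(C)C)OCc1ccccc1 | intermediate
16 | benzyl 11-[2-(benzyloxy)-6-oxocyclohexa-1,4-dien-1-yl]undecanoate (cyclohexadienone, not isolated) | O=C(CCCCCCCCCCC1=C(OCc2ccccc2)CC=CC1=O)OCc1ccccc1 | intermediate
17 | benzyl 11-[2-(benzyloxy)-6-hydroxyphenyl]undecanoate | O=C(CCCCCCCCCCc1c(O)cccc1OCc2ccccc2)OCc3ccccc3 | intermediate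
18 | 11-[2-(benzyloxy)-6-hydroxyphenyl]undecanoic acid | OC(=O)CCCCCCCCCCc1c(O)cccc1OCc2ccccc2 | intermediate
19 | acetic 11-[2-(acetyloxy)-6-(benzyloxy)phenyl]undecanoic anhydride (mixed anhydride, not isolated) | CC(=O)OC(=O)CCCCCCCCCCc1c(OC(C)=O)cccc1OCc2ccccc2 | intermediate
20 | 11-[2-(acetyloxy)-6-(benzyloxy)phenyl]undecanoic acid | CC(=O)Oc1cccc(OCc2ccccc2)c1CCCCCCCCCCC(=O)O | intermediate
21 | phloroglucinol | Oc1cc(O)cc(O)c1 | starting material
22 | benzene-1,3,5-triyl triacetate | CC(=O)Oc1cc(OC(C)=O)cc(OC(C)=O)c1 | intermediate
23 | 1,3,5-tris(benzyloxy)benzene | c1ccc(COc2cc(OCc3ccccc3)cc(OCc3ccccc3)c2)cc1 | intermediate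
24 | 11-[2-(acetyloxy)-6-(benzyloxy)phenyl]undecanoic trifluoroacetic anhydride (acyl trifluoroacetate, not isolated) | CC(=O)Oc1cccc(OCc2ccccc2)c1CCCCCCCCCCC(=O)OC(=O)C(F)(F)F | intermediate
25 | 3-(benzyloxy)-2-{11-oxo-11-[2,4,6-tris(benzyloxy)phenyl]undecyl}phenyl acetate | CC(=O)Oc1cccc(OCc2ccccc2)c1CCCCCCCCCCC(=O)c3c(OCc4ccccc4)cc(OCc5ccccc5)cc3OCc6ccccc6 | intermediate
26 | 3-hydroxy-2-[11-oxo-11-(2,4,6-trihydroxyphenyl)undecyl]phenyl acetate | CC(=O)Oc1cccc(O)c1CCCCCCCCCCC(=O)c1c(O)cc(O)cc1O | target

**Step count**

Total: 14 steps. Longest linear sequence: 12 steps (steps 1 to 10, then 13 and 14); the side branch to 23 takes steps 11 and 12.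

**Steps most likely to fail**

Step 5. The enone may polymerise or take up a second enone before the ring closes, or the sequence may stall at the open adduct under equilibrating methoxide. The fallback separates the two bond formations and replaces the anionic conjugate addition by a Lewis-acid one. It sets out from 8, which is treated with 1-methoxy-1-(trimethylsilyloxy)ethene and TiCl4 in CH2Cl2 at −78 °C (Mukaiyama–Michael addition, aqueous work-up) to give dimethyl 5-oxoheptadecanedioate F1. Claisen cyclisation of this δ-keto ester with NaOMe in refluxing toluene, again possible only through the six-membered ring, should give methyl 11-(2,6-dioxocyclohexyl)undecanoate F2. Saponification with aqueous NaOH and acidification returns the route at 13, with no decarboxylation needed.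

Step 8. The benzyl enol ether may be hydrolysed back to the dione during silylation, or the dehydrogenation may stop short of the phenol. The fallback inverts aromatisation and desymmetrisation. It sets out from 13, which is dehydrogenated over 10% Pd/C in refluxing p-cymene to 11-(2,6-dihydroxyphenyl)undecanoic acid F3. Alkylation of F3 with benzyl bromide (2 equiv) and K2CO3 in DMF benzylates the carboxylate and, statistically, one phenol. After separation from the bis-ether and the un-etherified ester, both of which can be recycled, the route is rejoined at 17.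

Step 13. The trifluoroacetic acid released may strip benzyl ethers from the electron-rich ring, 23 may be trifluoroacetylated in competition, or the activated acid may attack ring A of another molecule. The fallback makes the ketone bond by cross-coupling and sets out from 20 and 23. Compound 20 is converted with oxalyl chloride and catalytic DMF into 11-[2-(acetyloxy)-6-(benzyloxy)phenyl]undecanoyl chloride F4. Compound 23 is brominated with N-bromosuccinimide in CH2Cl2 to 2-bromo-1,3,5-tris(benzyloxy)benzene F5. Bromine–lithium exchange with n-BuLi in THF at −78 °C gives [2,4,6-tris(benzyloxy)phenyl]lithium F6, and transmetalation with ZnCl2 gives chlorido[2,4,6-tris(benzyloxy)phenyl]zinc F7. Negishi acylation of F7 with F4, catalysed by Pd(PPh3)4 in THF, tolerates the aryl acetate and returns the route at 25.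

**Further compounds**

F1 | step 5 | dimethyl 5-oxoheptadecanedioate | COC(=O)CCCC(=O)CCCCCCCCCCCC(=O)OC
F2 | step 5 | methyl 11-(2,6-dioxocyclohexyl)undecanoate | COC(=O)CCCCCCCCCCC1C(=O)CCCC1=O
F3 | step 8 | 11-(2,6-dihydroxyphenyl)undecanoic acid | OC(=O)CCCCCCCCCCc1c(O)cccc1O
F4 | step 13 | 11-[2-(acetyloxy)-6-(benzyloxy)phenyl]undecanoyl chloride | CC(=O)Oc1cccc(OCc2ccccc2)c1CCCCCCCCCCC(=O)Cl
F5 | step 13 | 2-bromo-1,3,5-tris(benzyloxy)benzene | Brc1c(OCc2ccccc2)cc(OCc3ccccc3)cc1OCc4ccccc4
F6 | step 13 | [2,4,6-tris(benzyloxy)phenyl]lithium | [Li]c1c(OCc2ccccc2)cc(OCc3ccccc3)cc1OCc4ccccc4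
F7 | step 13 | chlorido[2,4,6-tris(benzyloxy)phenyl]zinc | Cl[Zn]c1c(OCc2ccccc2)cc(OCc3ccccc3)cc1OCc4ccccc4
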